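**Assumption:** the target is a planar flavonol with no stereocentre, so there is no enantiomer to control; compounds 1 and 4 are taken as catalogue items.

## Retrosynthetic overview

1. Target 10 ⇐ tetra-O-benzyl flavonol 9 by global hydrogenolysis (neutral, so the 8-OMe cannot migrate to C6 by Wessely–Moser ring opening).
2. 9 ⇐ flavone 7 by C2=C3 epoxidation and acid isomerisation (3-OH installed last on the finished pyranone).
3. 7 ⇐ Claisen condensation of A-ring ketone 3 with B-ring ester 5, then cyclodehydration; the single free phenol of 3 fixes the 8-OMe regiochemistry.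
4. 3 ⇐ bought 2-hydroxy-4,6-bis(benzyloxy)acetophenone 1 by ortho-iodination and Cu-catalysed methoxylation; 5 ⇐ bought methyl 4-O-methylgallate 4 by benzylation.
5. Ring order: rings A and B are bought; ring C (the pyranone) is the only ring formed, in step 4.

## Route

Step 1
Reactants: 1 1-[2,4-bis(benzyloxy)-6-hydroxyphenyl]ethan-1-one
Product: 2 1-[4,6-bis(benzyloxy)-2-hydroxy-3-iodophenyl]ethan-1-one
Conditions: BnMe3N·ICl2 (1.05 equiv), NaHCO3, CH2Cl2/MeOH, rt
Reagents that add atoms: benzyltrimethylammonium dichloroiodate, C[N+](C)(C)Cc1ccccc1.Cl[I-]Cl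
Why: Electrophilic aromatic iodination in which the chelated 2-OH directs to its ortho carbon C3 (the other free site, C5, is flanked by two bulky OBn groups), and one equivalent of reagent avoids di-iodination; no stereocentre.

Step 2
Reactants: 2 1-[4,6-bis(benzyloxy)-2-hydroxy-3-iodophenyl]ethan-1-one
Product: 3 1-[4,6-bis(benzyloxy)-2-hydroxy-3-methoxyphenyl]ethan-1-one
Conditions: NaOMe (5 equiv), CuI (20 mol%), DMF/MeOH, 110 °C; dilute HCl work-up
Reagents that add atoms: sodium methoxide, C[O-].[Na+]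
Why: Ullmann-type Cu(I)-catalysed C–O coupling of an o-iodophenol with methoxide (the same reactivity as the classical 5-halovanillin to syringaldehyde conversion), which benzyl ethers and the aryl ketone tolerate; no stereocentre.

Step 3
Reactants: 4 methyl 3,5-dihydroxy-4-methoxybenzoate
Product: 5 methyl 3,5-bis(benzyloxy)-4-methoxybenzoate
Conditions: BnBr (2.3 equiv), K2CO3, DMF, 60 °C
Reagents that add atoms: benzyl bromide, BrCc1ccccc1
Why: Williamson ether synthesis on both phenols under carbonate conditions that leave the methyl ester untouched; no stereocentre.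

Step 4
Reactants: 3 1-[4,6-bis(benzyloxy)-2-hydroxy-3-methoxyphenyl]ethan-1-one; 5 methyl 3,5-bis(benzyloxy)-4-methoxybenzoate
Product: 7 5,7-bis(benzyloxy)-2-[3,5-bis(benzyloxy)-4-methoxyphenyl]-8-methoxy-4H-chromen-4-one, via β-diketone 6 (not isolated)
Conditions: LiHMDS (4 equiv), THF, −78 °C → rt; AcOH quench; then AcOH, NaOAc, 100 °C
Reagents that add atoms: none
Why: Crossed Claisen condensation of the phenoxide/enolate dianion of 3 with the non-enolisable ester gives the β-diketone, and cyclodehydration through the only free phenol in buffered acetic acid closes the γ-pyrone without cleaving benzyl ethers; no stereocentre.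

Step 5
Reactants: 7 5,7-bis(benzyloxy)-2-[3,5-bis(benzyloxy)-4-methoxyphenyl]-8-methoxy-4H-chromen-4-one
Product: 9 5,7-bis(benzyloxy)-2-[3,5-bis(benzyloxy)-4-methoxyphenyl]-3-hydroxy-8-methoxy-4H-chromen-4-one, via flavone 2,3-epoxide 8 (not isolated)
Conditions: DMDO (acetone solution, 3–5 equiv), CH2Cl2, 0 °C → rt; then p-TsOH (cat.), CH2Cl2, rt
Reagents that add atoms: dimethyldioxirane, CC1(C)OO1
Why: Dioxirane epoxidation of the chromone C2=C3 bond gives the racemic cis-fused epoxide, which acid opens at C2 (oxocarbenium) and loss of H-3 re-aromatises the pyranone to the 3-hydroxyflavone, erasing both transient stereocentres.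

Step 6
Reactants: 9 5,7-bis(benzyloxy)-2-[3,5-bis(benzyloxy)-4-methoxyphenyl]-3-hydroxy-8-methoxy-4H-chromen-4-one
Product: 10 3,5,7-trihydroxy-2-(3,5-dihydroxy-4-methoxyphenyl)-8-methoxy-4H-chromen-4-one
Conditions: H2 (1 atm), 10% Pd/C, THF/MeOH, rt
Reagents that add atoms: none
Why: Pd-catalysed hydrogenolysis removes all four O-benzyl groups while methyl ethers and the flavonol core survive, and the neutral conditions exclude acid-mediated 8-OMe/6-OMe isomerisation; no stereocentre in the target.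

## Compound list

1 | 1-[2,4-bis(benzyloxy)-6-hydroxyphenyl]ethan-1-one | CC(=O)c1c(O)cc(OCc2ccccc2)cc1OCc1ccccc1 | starting material
2 | 1-[4,6-bis(benzyloxy)-2-hydroxy-3-iodophenyl]ethan-1-one | CC(=O)c1c(O)c(I)c(OCc2ccccc2)cc1OCc1ccccc1 | intermediate
3 | 1-[4,6-bis(benzyloxy)-2-hydroxy-3-methoxyphenyl]ethan-1-one | CC(=O)c1c(O)c(OC)c(OCc2ccccc2)cc1OCc1ccccc1 | intermediate
4 | methyl 3,5-dihydroxy-4-methoxybenzoate | COC(=O)c1cc(O)c(OC)c(O)c1 | starting material
5 | methyl 3,5-bis(benzyloxy)-4-methoxybenzoate | COC(=O)c1cc(OCc2ccccc2)c(OC)c(OCc2ccccc2)c1 | intermediate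
6 | 1-[4,6-bis(benzyloxy)-2-hydroxy-3-methoxyphenyl]-3-[3,5-bis(benzyloxy)-4-methoxyphenyl]propane-1,3-dione | COc1c(OCc2ccccc2)cc(OCc2ccccc2)c(C(=O)CC(=O)c2cc(OCc3ccccc3)c(OC)c(OCc3ccccc3)c2)c1O | intermediate (not isolated)
7 | 5,7-bis(benzyloxy)-2-[3,5-bis(benzyloxy)-4-methoxyphenyl]-8-methoxy-4H-chromen-4-one | COc1c(OCc2ccccc2)cc(OCc2ccccc2)c2c(=O)cc(-c3cc(OCc4ccccc4)c(OC)c(OCc4ccccc4)c3)oc12 | intermediate
8 | 5,7-bis(benzyloxy)-2-[3,5-bis(benzyloxy)-4-methoxyphenyl]-2,3-epoxy-8-methoxy-2,3-dihydro-4H-chromen-4-one (racemic, cis-fused oxirane; one enantiomer drawn) | COc1c(OCc2ccccc2)cc(OCc2ccccc2)c2c1O[C@@]1(c3cc(OCc4ccccc4)c(OC)c(OCc4ccccc4)c3)O[C@H]1C2=O | intermediate (not isolated)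
9 | 5,7-bis(benzyloxy)-2-[3,5-bis(benzyloxy)-4-methoxyphenyl]-3-hydroxy-8-methoxy-4H-chromen-4-one | COc1c(OCc2ccccc2)cc(OCc2ccccc2)c2c(=O)c(O)c(-c3cc(OCc4ccccc4)c(OC)c(OCc4ccccc4)c3)oc12 | intermediate
10 | 3,5,7-trihydroxy-2-(3,5-dihydroxy-4-methoxyphenyl)-8-methoxy-4H-chromen-4-one (achiral) | COc1c(O)cc(-c2oc3c(OC)c(O)cc(O)c3c(=O)c2O)cc1O | target

## Summary

Total step count: 6.
Longest linear sequence: 5 steps (1 → 2 → 3 → 7 → 9 → 10; steps 1, 2, 4, 5, 6).

## Steps most likely to fail, with fallbacks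

**Step 2 (Cu-catalysed methoxylation of the hindered o-iodophenol).** The risk is reduction back to 1 or stalled coupling on the electron-rich phenoxide. The fallback sets out from 2 and moves the C–O coupling to a stage where the iodide is no longer next to a phenoxide and the ketone is no longer enolisable. Condensing 2 with ester 5 under the step 4 conditions (LiHMDS, THF; then AcOH/NaOAc, 100 °C) gives 1-[4,6-bis(benzyloxy)-2-hydroxy-3-iodophenyl]-3-[3,5-bis(benzyloxy)-4-methoxyphenyl]propane-1,3-dione F1 in the flask. This cyclises to 5,7-bis(benzyloxy)-2-[3,5-bis(benzyloxy)-4-methoxyphenyl]-8-iodo-4H-chromen-4-one F2. Methanolysis of this neutral aryl iodide (NaOMe, CuBr, DMF/MeOH, 90 °C) then gives flavone 7, where the fallback comes back to the route.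

**Step 5 (DMDO epoxidation of the chromone).** The risk is that oxidation of the electron-poor C2=C3 bond is slow, while two electron-rich rings and four benzylic ethers can compete. The fallback sets out from 3 (with 5 as the B-ring source) and builds the 3-OH during ring closure instead. Reduction of 5 (LiAlH4, THF, 0 °C) gives [3,5-bis(benzyloxy)-4-methoxyphenyl]methanol F5. Oxidation (MnO2, CH2Cl2, rt) gives 3,5-bis(benzyloxy)-4-methoxybenzaldehyde F6. Claisen–Schmidt condensation with 3 (KOH, EtOH/THF, rt) gives (E)-1-[4,6-bis(benzyloxy)-2-hydroxy-3-methoxyphenyl]-3-[3,5-bis(benzyloxy)-4-methoxyphenyl]prop-2-en-1-one F7. Algar–Flynn–Oyamada oxidation (30% H2O2, NaOH, MeOH/THF, 0 °C, kept cold because 6'-alkoxy chalcones can divert to aurones) passes through racemic trans-5,7-bis(benzyloxy)-2-[3,5-bis(benzyloxy)-4-methoxyphenyl]-3-hydroxy-8-methoxy-2,3-dihydro-4H-chromen-4-one F8 and gives flavonol 9, where the fallback comes back to the route.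

**Step 4 (intermolecular Claisen on the di-ortho-substituted ketone dianion).** The risk is low conversion with the methyl ester. The fallback sets out from 3 and 5 and makes the C–C bond by intramolecular acyl transfer. Saponification of 5 (LiOH, THF/MeOH/H2O, 50 °C) gives 3,5-bis(benzyloxy)-4-methoxybenzoic acid F3. Esterification of the phenol of 3 with it (EDC·HCl, DMAP, CH2Cl2, rt) gives 2-acetyl-3,5-bis(benzyloxy)-6-methoxyphenyl 3,5-bis(benzyloxy)-4-methoxybenzoate F4. Baker–Venkataraman rearrangement (KOH, pyridine, 50 °C) then delivers β-diketone 6, where the fallback comes back to the route; 6 is cyclised to 7 with AcOH/NaOAc as in step 4.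

## Further compounds

F1 | step 2 | 1-[4,6-bis(benzyloxy)-2-hydroxy-3-iodophenyl]-3-[3,5-bis(benzyloxy)-4-methoxyphenyl]propane-1,3-dione | O=C(CC(=O)c1cc(OCc2ccccc2)c(OC)c(OCc2ccccc2)c1)c1c(O)c(I)c(OCc2ccccc2)cc1OCc1ccccc1
F2 | step 2 | 5,7-bis(benzyloxy)-2-[3,5-bis(benzyloxy)-4-methoxyphenyl]-8-iodo-4H-chromen-4-one | Ic1c(OCc2ccccc2)cc(OCc2ccccc2)c2c(=O)cc(-c3cc(OCc4ccccc4)c(OC)c(OCc4ccccc4)c3)oc12
F3 | step 4 | 3,5-bis(benzyloxy)-4-methoxybenzoic acid | OC(=O)c1cc(OCc2ccccc2)c(OC)c(OCc2ccccc2)c1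
F4 | step 4 | 2-acetyl-3,5-bis(benzyloxy)-6-methoxyphenyl 3,5-bis(benzyloxy)-4-methoxybenzoate | CC(=O)c1c(OC(=O)c2cc(OCc3ccccc3)c(OC)c(OCc3ccccc3)c2)c(OC)c(OCc2ccccc2)cc1OCc1ccccc1
F5 | step 5 | [3,5-bis(benzyloxy)-4-methoxyphenyl]methanol | OCc1cc(OCc2ccccc2)c(OC)c(OCc2ccccc2)c1
F6 | step 5 | 3,5-bis(benzyloxy)-4-methoxybenzaldehyde | O=Cc1cc(OCc2ccccc2)c(OC)c(OCc2ccccc2)c1
F7 | step 5 | (E)-1-[4,6-bis(benzyloxy)-2-hydroxy-3-methoxyphenyl]-3-[3,5-bis(benzyloxy)-4-methoxyphenyl]prop-2-en-1-one | COc1c(OCc2ccccc2)cc(OCc2ccccc2)c(C(=O)/C=C/c2cc(OCc3ccccc3)c(OC)c(OCc3ccccc3)c2)c1O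
F8 | step 5 | trans-5,7-bis(benzyloxy)-2-[3,5-bis(benzyloxy)-4-methoxyphenyl]-3-hydroxy-8-methoxy-2,3-dihydro-4H-chromen-4-one (racemic; one enantiomer drawn) | COc1c(OCc2ccccc2)cc(OCc2ccccc2)c2c1O[C@H](c1cc(OCc3ccccc3)c(OC)c(OCc3ccccc3)c1)[C@@H](O)C2=O
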